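**Retrosynthetic overview**
1. Last bond: the aryl ether C–O, by Mitsunobu coupling of 7‑hydroxy‑8‑methoxycoumarin (12) with the complete side‑chain epoxy diol (10).
2. 10 comes from a Payne rearrangement (inversion at C6) of a trans‑2,3‑disubstituted epoxide carrying a tertiary carbinol (8/9).
3. Key C6–C7 bond: an α‑lithiated terminal epoxide (oxiranyl anion, a nucleophilic epoxide carbon) adds to acetone; the single stereocentre of (S)‑epichlorohydrin controls both C5 and C6.
4. The terminal epoxide (6) comes from (S)‑epichlorohydrin and acetylene, with Negishi carboalumination/hydroxymethylation setting the E‑trisubstituted alkene.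
5. Ring order: oxirane C5–C6 (step 3), transposed to oxirane C6–C7 (step 5); pyranone ring of the coumarin by Pechmann condensation (step 6); the benzene ring is bought.

Convention and assumption: side‑chain carbons are numbered C1 (OCH2) to C7 (CMe2); small atom‑delivering reagents (acetylene, Me3Al, formaldehyde, TBSCl, acetone, malic acid) are given with SMILES in the steps and are not numbered.

**Step 1**
Reactants: 1 (S)‑epichlorohydrin
Product: 2 (2S)‑1‑chloropent‑4‑yn‑2‑ol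
Conditions: HC≡CH, n‑BuLi, THF, −78 °C; BF3·OEt2 (promoter); then 1, −78 °C; H2O
Reagents that add atoms: acetylene, C#C (used as lithium acetylide, [Li]C#C)
Why: Yamaguchi–Hirao alkynylation, in which the BF3‑activated epoxide is opened by lithium acetylide only at the unsubstituted ring carbon, so the C–O stereocentre of 1 is carried over unchanged (it becomes C5, S) and the C–Cl bond is untouched at −78 °C.

**Step 2**
Reactants: 2 (2S)‑1‑chloropent‑4‑yn‑2‑ol
Product: 4 (2E,5S)‑6‑chloro‑3‑methylhex‑2‑ene‑1,5‑diol, via alkenylalane 3 (not isolated)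
Conditions: Me3Al (3 equiv), Cp2ZrCl2 (0.25 equiv), CH2Cl2, 0 °C→rt; concentrate; n‑BuLi, THF/hexane, −78→0 °C; (CH2O)n, rt; aqueous work‑up
Reagents that add atoms: trimethylaluminium, C[Al](C)C; paraformaldehyde (formaldehyde), C=O
Why: Negishi Zr‑catalysed carboalumination adds Me–Al syn across the terminal alkyne (Me to the internal carbon) and the alkenylalane, after ate‑complex formation, is hydroxymethylated by formaldehyde with retention, giving the E‑trisubstituted allylic alcohol (CH2OH cis to CH3) while the free OH rides along as its aluminium alkoxide and the stereocentre is not involved.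

**Step 3**
Reactants: 4 (2E,5S)‑6‑chloro‑3‑methylhex‑2‑ene‑1,5‑diol
Product: 6 tert‑butyl(dimethyl){[(2E)‑3‑methyl‑4‑[(2S)‑oxiran‑2‑yl]but‑2‑en‑1‑yl]oxy}silane, via sodium epoxy alkoxide 5 (not isolated)
Conditions: NaH (2.2 equiv), THF, 0 °C→rt; then TBSCl (1.1 equiv), 0 °C→rt
Reagents that add atoms: tert‑butyldimethylsilyl chloride (TBSCl), CC(C)(C)[Si](C)(C)Cl
Why: intramolecular Williamson ring closure of the chlorohydrin alkoxide (only the CH2Cl carbon is attacked, so C5 stays S) followed by in‑flask silylation of the remaining primary sodium alkoxide (NaH/TBSCl monosilylation).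

**Step 4 (key step)**
Reactants: 6 tert‑butyl(dimethyl){[(2E)‑3‑methyl‑4‑[(2S)‑oxiran‑2‑yl]but‑2‑en‑1‑yl]oxy}silane
Product: 8 2‑[(2R,3S)‑3‑[(2E)‑4‑{[tert‑butyl(dimethyl)silyl]oxy}‑2‑methylbut‑2‑en‑1‑yl]oxiran‑2‑yl]propan‑2‑ol, via oxiranyllithium 7 (not isolated)
Conditions: s‑BuLi (1.5 equiv), (−)‑sparteine (1.5 equiv), hexane, −90 °C, 2 h; acetone (3 equiv), −90→0 °C; H2O
Reagents that add atoms: acetone, CC(C)=O
Why: ligand‑assisted α‑lithiation of a terminal epoxide (Hodgson conditions) removes the ring CH2 hydrogen trans to the side chain, and the configurationally stable oxiranyllithium – an epoxide carbon acting as a nucleophile (α‑oxy carbanion, reversed polarity) – adds to the carbonyl carbon of acetone with retention, so two normally electrophilic carbons are joined as C6–C7 and C6 is set (R, trans to C5) by substrate control.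

**Step 5**
Reactants: 8 2‑[(2R,3S)‑3‑[(2E)‑4‑{[tert‑butyl(dimethyl)silyl]oxy}‑2‑methylbut‑2‑en‑1‑yl]oxiran‑2‑yl]propan‑2‑ol
Product: 10 (2E,5S)‑5‑[(2S)‑3,3‑dimethyloxiran‑2‑yl]‑3‑methylpent‑2‑ene‑1,5‑diol, via desilylated trans‑epoxy diol 9 (not isolated)
Conditions: TBAF (1.5 equiv), THF, 0 °C→rt; then 0.5 M aq NaOH, t‑BuOH, rt (one pot)
Reagents that add atoms: none
Why: fluoride desilylation followed by base‑mediated Payne rearrangement, in which the tertiary alkoxide opens the adjacent epoxide at C6 by 3‑exo‑tet attack with inversion (R→S) while the old epoxide oxygen stays on C5 (S retained), the equilibrium lying on the side of the trisubstituted epoxide/secondary carbinol, to give the erythro (5S,6S) epoxy alcohol.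

**Step 6**
Reactants: 11 2‑methoxybenzene‑1,3‑diol (2‑methoxyresorcinol)
Product: 12 7‑hydroxy‑8‑methoxy‑2H‑chromen‑2‑one
Conditions: DL‑malic acid (1.1 equiv), conc. H2SO4, 100–120 °C; ice‑water
Reagents that add atoms: DL‑malic acid, OC(CC(O)=O)C(O)=O
Why: von Pechmann condensation, in which malic acid is decarbonylated to formylacetic acid that attacks the activated position ortho to one OH of the symmetric resorcinol and lactonises, forming the pyranone ring with OMe at C8 and the free OH at C7.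

**Step 7**
Reactants: 10 (2E,5S)‑5‑[(2S)‑3,3‑dimethyloxiran‑2‑yl]‑3‑methylpent‑2‑ene‑1,5‑diol; 12 7‑hydroxy‑8‑methoxy‑2H‑chromen‑2‑one
Product: 13 7‑{[(2E,5S)‑5‑[(2S)‑3,3‑dimethyloxiran‑2‑yl]‑5‑hydroxy‑3‑methylpent‑2‑en‑1‑yl]oxy}‑8‑methoxy‑2H‑chromen‑2‑one (CNP0166233.1)
Conditions: PPh3 (1.2 equiv), DIAD (1.2 equiv), THF, 0 °C→rt
Reagents that add atoms: none
Why: Mitsunobu etherification, in which the acidic coumarin 7‑OH (pKa ≈ 8) displaces the activated primary allylic alcohol by SN2 (alkene geometry and both stereocentres untouched) while the hindered secondary carbinol next to the epoxide does not compete at 0 °C.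

**Compound list**
1 | (S)‑epichlorohydrin, (2S)‑2‑(chloromethyl)oxirane | ClC[C@@H]1CO1 | starting material
2 | (2S)‑1‑chloropent‑4‑yn‑2‑ol | ClC[C@@H](O)CC#C | intermediate
3 | [(1E,4S)‑5‑chloro‑4‑[(dimethylalumanyl)oxy]‑2‑methylpent‑1‑en‑1‑yl]dimethylalumane (alkenylalane, formed in the flask) | C[Al](C)/C=C(\C)C[C@@H](CCl)O[Al](C)C | intermediate
4 | (2E,5S)‑6‑chloro‑3‑methylhex‑2‑ene‑1,5‑diol | ClC[C@@H](O)C/C(C)=C/CO | intermediate
5 | sodium (2E)‑3‑methyl‑4‑[(2S)‑oxiran‑2‑yl]but‑2‑en‑1‑olate (formed in the flask) | [Na+].[O-]C/C=C(\C)C[C@H]1CO1 | intermediate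
6 | tert‑butyl(dimethyl){[(2E)‑3‑methyl‑4‑[(2S)‑oxiran‑2‑yl]but‑2‑en‑1‑yl]oxy}silane | CC(C)(C)[Si](C)(C)OC/C=C(\C)C[C@H]1CO1 | intermediate
7 | {(2S,3S)‑3‑[(2E)‑4‑{[tert‑butyl(dimethyl)silyl]oxy}‑2‑methylbut‑2‑en‑1‑yl]oxiran‑2‑yl}lithium (Li trans to the side chain, formed in the flask) | [Li][C@@H]1O[C@H]1C/C(C)=C/CO[Si](C)(C)C(C)(C)C | intermediate
8 | 2‑[(2R,3S)‑3‑[(2E)‑4‑{[tert‑butyl(dimethyl)silyl]oxy}‑2‑methylbut‑2‑en‑1‑yl]oxiran‑2‑yl]propan‑2‑ol | CC(C)(O)[C@@H]1O[C@H]1C/C(C)=C/CO[Si](C)(C)C(C)(C)C | intermediate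
9 | 2‑[(2R,3S)‑3‑[(2E)‑4‑hydroxy‑2‑methylbut‑2‑en‑1‑yl]oxiran‑2‑yl]propan‑2‑ol (formed in the flask) | CC(C)(O)[C@@H]1O[C@H]1C/C(C)=C/CO | intermediate
10 | (2E,5S)‑5‑[(2S)‑3,3‑dimethyloxiran‑2‑yl]‑3‑methylpent‑2‑ene‑1,5‑diol | OC/C=C(\C)C[C@H](O)[C@@H]1OC1(C)C | intermediate
11 | 2‑methoxybenzene‑1,3‑diol | COc1c(O)cccc1O | starting material
12 | 7‑hydroxy‑8‑methoxy‑2H‑chromen‑2‑one | COc1c(O)ccc2ccc(=O)oc12 | intermediate
13 | 7‑{[(2E,5S)‑5‑[(2S)‑3,3‑dimethyloxiran‑2‑yl]‑5‑hydroxy‑3‑methylpent‑2‑en‑1‑yl]oxy}‑8‑methoxy‑2H‑chromen‑2‑one | COc1c(OC/C=C(\C)C[C@H](O)[C@@H]2OC2(C)C)ccc2ccc(=O)oc12 | target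

**Step count and risk**
Total steps: 7. Longest linear sequence: 6 (steps 1, 2, 3, 4, 5, 7).

Most likely to fail, in this order: step 4, step 2, step 5.

Step 4 is the main risk. The C4 hydrogens of 6 are allylic and β to the epoxide oxygen, and the allylic silyl ether CH2 is also acidic, so β‑elimination or allylic deprotonation may compete with α‑lithiation. The fallback sets out from 6 and comes back at 10, and it gives up the oxiranyl‑anion bond construction. Epoxide 6 is homologated with dimethylsulfonium methylide (Me3S+ I−, n‑BuLi, THF, −10 °C→rt) to the allylic alcohol (3S,5E)‑7‑{[tert‑butyl(dimethyl)silyl]oxy}‑5‑methylhepta‑1,5‑dien‑3‑ol F1, with C5 retained. Cross‑metathesis of its vinyl group with 2‑methylbut‑2‑ene (Grubbs II, 40 °C) gives (4S,6E)‑8‑{[tert‑butyl(dimethyl)silyl]oxy}‑2,6‑dimethylocta‑2,6‑dien‑4‑ol F2. Hydroxyl‑directed Sharpless epoxidation (Ti(OiPr)4, L‑(+)‑DIPT, TBHP, CH2Cl2, −20 °C), which I expect to be the matched case for the S carbinol, gives the erythro product (1S,3E)‑5‑{[tert‑butyl(dimethyl)silyl]oxy}‑1‑[(2S)‑3,3‑dimethyloxiran‑2‑yl]‑3‑methylpent‑3‑en‑1‑ol F3. TBAF then gives 10.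

Step 2 is the second risk. Making the ate complex with n‑BuLi turns the β‑chloro aluminium alkoxide into a better nucleophile, which may close to an epoxide early and be opened by the alanate. The fallback sets out from 2 and comes back at 4. After the same carboalumination, alkenylalane 3 is acylated directly with ethyl chloroformate (no ate complex needed) to ethyl (2E,5S)‑6‑chloro‑5‑hydroxy‑3‑methylhex‑2‑enoate F4. DIBAL‑H (CH2Cl2, −78 °C) reduces F4 to 4.

Step 5 is the third risk. The one‑pot desilylation/Payne equilibration may stall or give hydrolysis by‑products, and it leaves a secondary OH to compete in step 7. The fallback sets out from 8 and comes back at 13. Buffered desilylation (TBAF/AcOH, THF) gives 9, which is isolated; its tertiary OH is inert in a Mitsunobu reaction. Coupling 9 with 12 (PPh3, DIAD, THF) gives 7‑{[(2E)‑4‑[(2S,3R)‑3‑(2‑hydroxypropan‑2‑yl)oxiran‑2‑yl]‑3‑methylbut‑2‑en‑1‑yl]oxy}‑8‑methoxy‑2H‑chromen‑2‑one F5. The Payne rearrangement is then run last on F5 under aprotic conditions (cat. NaH, THF, 0 °C) to give 13.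

**Further compounds**
F1 | step 4 | (3S,5E)‑7‑{[tert‑butyl(dimethyl)silyl]oxy}‑5‑methylhepta‑1,5‑dien‑3‑ol | CC(C)(C)[Si](C)(C)OC/C=C(\C)C[C@H](O)C=C
F2 | step 4 | (4S,6E)‑8‑{[tert‑butyl(dimethyl)silyl]oxy}‑2,6‑dimethylocta‑2,6‑dien‑4‑ol | CC(C)(C)[Si](C)(C)OC/C=C(\C)C[C@H](O)C=C(C)C
F3 | step 4 | (1S,3E)‑5‑{[tert‑butyl(dimethyl)silyl]oxy}‑1‑[(2S)‑3,3‑dimethyloxiran‑2‑yl]‑3‑methylpent‑3‑en‑1‑ol | CC(C)(C)[Si](C)(C)OC/C=C(\C)C[C@H](O)[C@@H]1OC1(C)C
F4 | step 2 | ethyl (2E,5S)‑6‑chloro‑5‑hydroxy‑3‑methylhex‑2‑enoate | CCOC(=O)/C=C(\C)C[C@H](O)CCl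
F5 | step 5 | 7‑{[(2E)‑4‑[(2S,3R)‑3‑(2‑hydroxypropan‑2‑yl)oxiran‑2‑yl]‑3‑methylbut‑2‑en‑1‑yl]oxy}‑8‑methoxy‑2H‑chromen‑2‑one | COc1c(OC/C=C(\C)C[C@@H]2O[C@H]2C(C)(C)O)ccc2ccc(=O)oc12
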